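Ring A (C1 carries the C7 methylene, C2/C3 bromine, C4/C5 oxygen, C6 hydrogen) is traced back to a non-aromatic 2-methoxycyclohex-2-enone. This works because the C7 branch at C1 sits para to the C4 oxygen and the C5 oxygen is its neighbour. Cutting C1–C2 and C5–C6 leaves a 3-arylpropanal and 1-methoxybut-3-en-2-one. One amine-catalysed Michael/aldol condensation sequence forges both bonds, closes ring A and fixes C4=O, C5–OMe and C7 in their final positions. The aldehyde already holds ring B as a bromo tris-tosylate, so ring B stays inert until the final unmasking. Dehydrogenation, dibromination and deprotection complete the target.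

Key step: step 5

Numbering: ring A = C1 (bears C7), C2 and C3 (Br), C4 and C5 (O), C6 (H). Ring B = C1′ (bears C7), C2′, C4′, C6′ (O), C3′ (Br), C5′ (H). Ts = 4-methylbenzenesulfonyl; tosyloxy = OTs.

Assumption: 1-methoxybut-3-en-2-one is treated as a purchasable, inhibitor-stabilised vinyl ketone that is distilled just before use.

Design points:
- **Early C3′ bromine.** It is installed first, on the formyl-deactivated triol, and passes through the key step as a spectator. Stopping the bromination of a free benzylphloroglucinol at one bromine at the end would be much harder. For this reason the side-chain C=C bond is reduced by hydride transfer, not over a hydrogenation metal.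
- **Aromatisation kept apart from ring A bromination.** Elemental bromine could attack the C5=C6 enol ether at C6, the one ring A position that must keep its hydrogen.
- **Aqueous base for sulfonate removal.** With no alcohol present, no alkyl tosylate can form and alkylate the freed phenoxides.

Step 1
Reactants: 1 2,4,6-trihydroxybenzaldehyde
Product: 2 3-bromo-2,4,6-trihydroxybenzaldehyde
Conditions: NBS (1.0 equiv, slow addition), MeCN, −30 °C → 0 °C, dark
Reagents that add atoms: N-bromosuccinimide, O=C1CCC(=O)N1Br
Why: Electrophilic aromatic bromination in which the formyl group tempers the ring and the first bromine lowers its reactivity further, so one equivalent of reagent in the cold should stop at the monobromide, and the two free ring positions are equivalent so no regiochemical question arises.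

Step 2
Reactants: 2 3-bromo-2,4,6-trihydroxybenzaldehyde, 3 4-methylbenzenesulfonyl chloride
Product: 4 3-bromo-2,4,6-tris(tosyloxy)benzaldehyde
Conditions: 3 (3.6 equiv), Et3N (5 equiv), 4-(dimethylamino)pyridine (10 mol %), CH2Cl2–MeCN, 0 °C → rt
Reagents that add atoms: 4-methylbenzenesulfonyl chloride (3), Cc1ccc(cc1)S(=O)(=O)Cl
Why: O-sulfonylation of phenols under nucleophilic catalysis should also reach the two chelated ortho hydroxyls, and the three sulfonates deactivate ring B toward bromine while tolerating ylides, ammonium salts, acid and oxidants.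

Step 3
Reactants: 4 3-bromo-2,4,6-tris(tosyloxy)benzaldehyde, 5 (triphenyl-λ5-phosphanylidene)acetaldehyde
Product: 6 (2E)-3-[3-bromo-2,4,6-tris(tosyloxy)phenyl]prop-2-enal
Conditions: 5 (1.1 equiv), toluene, 80 °C
Reagents that add atoms: (triphenyl-λ5-phosphanylidene)acetaldehyde (5), O=CC=P(c1ccccc1)(c1ccccc1)c1ccccc1
Why: Wittig olefination with a stabilised formyl ylide should give the E enal, and the electron-poor aryl aldehyde is a better electrophile than the enal product, which limits a second homologation.

Step 4
Reactants: 6 (2E)-3-[3-bromo-2,4,6-tris(tosyloxy)phenyl]prop-2-enal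
Product: 7 3-[3-bromo-2,4,6-tris(tosyloxy)phenyl]propanal
Conditions: diethyl 2,6-dimethyl-1,4-dihydropyridine-3,5-dicarboxylate (Hantzsch ester, 1.1 equiv), dibenzylammonium trifluoroacetate (10 mol %), THF, rt
Reagents that add atoms: none
Why: Iminium-catalysed transfer hydrogenation (organocatalytic conjugate reduction) delivers hydride only to the beta carbon of the enal iminium ion, so the C3′–Br bond, the sulfonates and the saturated aldehyde should be left untouched.

Step 5
Reactants: 7 3-[3-bromo-2,4,6-tris(tosyloxy)phenyl]propanal, 8 1-methoxybut-3-en-2-one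
Product: 11 rac-4-{[3-bromo-2,4,6-tris(tosyloxy)phenyl]methyl}-2-methoxycyclohex-2-en-1-one, via keto aldehyde 9 (not isolated), via cyclic aldol 10 (not isolated)
Conditions: 8 (1.5 equiv), Et2NSiMe3 (20 mol %), MeCN, rt → 50 °C; then evaporate, dibenzylammonium trifluoroacetate (20 mol %), 4 Å molecular sieves, toluene, 70 °C
Reagents that add atoms: 1-methoxybut-3-en-2-one (8), COCC(=O)C=C
Why: Diethylamine liberated from Et2NSiMe3 condenses with 7 to an enamine whose nucleophilic carbon (C1) adds to the unsubstituted vinyl terminus of 8 (C2), and hydrolysis of the resulting iminium ion releases keto aldehyde 9 and the amine. In the second stage the dibenzylammonium salt, a mild acid–base pair, enolises the ketone toward its methoxy-bearing CH2 (C5), C5 attacks the aldehyde carbon (C6) to give aldol 10, and loss of water delivers the conjugated enol-ether enone 11. The closest known chemistry is the amine-catalysed Michael addition of unbranched aldehydes to alkyl vinyl ketones followed by aldol condensation to 4-substituted cyclohex-2-enones, an organocatalytic form of the Robinson annulation, together with the established preference of alkoxymethyl ketones to react at the oxygenated carbon in amine-catalysed aldol reactions. Ring A closes in a 6-(enolendo)-exo-trig aldol mode. C1 is created from a planar achiral enamine with no controlling element, so 11 is a racemate, the two further centres of 10 disappear on dehydration, and C1 itself becomes sp2 in step 6. The step needs site selectivity in the closure and chemoselectivity against aldehyde self-condensation: the first is built into 9, since closure through C3 or through the aldehyde alpha carbon could only give a cyclobutane, and the second is served by the excess of the highly electrophilic vinyl ketone, by the bulky ring B beside the enamine and by weakly nucleophilic amines that leave the sulfonates alone.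

Step 6
Reactants: 11 rac-4-{[3-bromo-2,4,6-tris(tosyloxy)phenyl]methyl}-2-methoxycyclohex-2-en-1-one
Product: 12 4-{[3-bromo-2,4,6-tris(tosyloxy)phenyl]methyl}-2-methoxyphenol
Conditions: Pd(O2CCF3)2 (5 mol %), 2-(dimethylamino)pyridine (10 mol %), TsOH·H2O (20 mol %), O2 (1 atm), DMSO, 80 °C
Reagents that add atoms: none
Why: Palladium-catalysed aerobic dehydrogenation of a cyclohexenone, in which a divalent palladium enolate at C3 undergoes beta-hydride elimination from C2, the cross-conjugated dienone tautomerises to the C4 phenol and O2 reoxidises the metal, all without any electrophilic halogen that could enter at C6.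

Step 7
Reactants: 12 4-{[3-bromo-2,4,6-tris(tosyloxy)phenyl]methyl}-2-methoxyphenol
Product: 13 2,3-dibromo-4-{[3-bromo-2,4,6-tris(tosyloxy)phenyl]methyl}-6-methoxyphenol
Conditions: Br2 (2.1 equiv), AcOH–CH2Cl2, 0 °C → rt, dark
Reagents that add atoms: bromine, BrBr
Why: Electrophilic aromatic bromination with the regiocontrol known from the conversion of vanillin into its 5,6-dibromide, the free C4 hydroxyl directing to C3 and the C5 methoxy group directing para to C2, while C6 (meta to the hydroxyl and flanked on both sides) and the sulfonylated ring B should stay untouched.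

Step 8
Reactants: 13 2,3-dibromo-4-{[3-bromo-2,4,6-tris(tosyloxy)phenyl]methyl}-6-methoxyphenol
Product: 14 2-bromo-4-[(2,3-dibromo-4-hydroxy-5-methoxyphenyl)methyl]benzene-1,3,5-triol
Conditions: KOH (12 equiv), H2O–1,4-dioxane, 80 °C, argon; then 2 M HCl, 0 °C
Reagents that add atoms: none
Why: Alkaline hydrolysis of aryl sulfonates by attack of hydroxide at sulfur should free all three ring B phenols, the aryl bromides being inert on electron-rich phenoxide rings and exclusion of air guarding the polyphenolate against oxidation.

Step 9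
Reactants: 14 2-bromo-4-[(2,3-dibromo-4-hydroxy-5-methoxyphenyl)methyl]benzene-1,3,5-triol
Product: 15 vidalol A, 2-bromo-4-[(2,3-dibromo-4,5-dihydroxyphenyl)methyl]benzene-1,3,5-triol
Conditions: BBr3 (8 equiv), CH2Cl2, −78 °C → rt; then ice-water
Reagents that add atoms: none
Why: Lewis acid mediated aryl methyl ether cleavage, in which the borate formed at the neighbouring C4 hydroxyl brings boron onto the C5 methoxy oxygen, bromide removes the methyl group by SN2 attack and hydrolysis frees the catechol under acidic conditions that the polyphenol tolerates.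

Compound list
1 | 2,4,6-trihydroxybenzaldehyde | O=Cc1c(O)cc(O)cc1O | starting material
2 | 3-bromo-2,4,6-trihydroxybenzaldehyde | O=Cc1c(O)cc(O)c(Br)c1O | intermediate
3 | 4-methylbenzenesulfonyl chloride | Cc1ccc(cc1)S(=O)(=O)Cl | starting material
4 | 3-bromo-2,4,6-tris(tosyloxy)benzaldehyde | O=Cc1c(OS(=O)(=O)c2ccc(C)cc2)cc(OS(=O)(=O)c2ccc(C)cc2)c(Br)c1OS(=O)(=O)c2ccc(C)cc2 | intermediate
5 | (triphenyl-λ5-phosphanylidene)acetaldehyde | O=CC=P(c1ccccc1)(c1ccccc1)c1ccccc1 | starting material
6 | (2E)-3-[3-bromo-2,4,6-tris(tosyloxy)phenyl]prop-2-enal | O=C/C=C/c1c(OS(=O)(=O)c2ccc(C)cc2)cc(OS(=O)(=O)c2ccc(C)cc2)c(Br)c1OS(=O)(=O)c2ccc(C)cc2 | intermediate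
7 | 3-[3-bromo-2,4,6-tris(tosyloxy)phenyl]propanal | O=CCCc1c(OS(=O)(=O)c2ccc(C)cc2)cc(OS(=O)(=O)c2ccc(C)cc2)c(Br)c1OS(=O)(=O)c2ccc(C)cc2 | intermediate
8 | 1-methoxybut-3-en-2-one | COCC(=O)C=C | starting material
9 | rac-2-{[3-bromo-2,4,6-tris(tosyloxy)phenyl]methyl}-6-methoxy-5-oxohexanal | COCC(=O)CCC(C=O)Cc1c(OS(=O)(=O)c2ccc(C)cc2)cc(OS(=O)(=O)c2ccc(C)cc2)c(Br)c1OS(=O)(=O)c2ccc(C)cc2 | intermediate
10 | 4-{[3-bromo-2,4,6-tris(tosyloxy)phenyl]methyl}-3-hydroxy-2-methoxycyclohexan-1-one (racemic mixture of diastereomers) | COC1C(O)C(Cc2c(OS(=O)(=O)c3ccc(C)cc3)cc(OS(=O)(=O)c3ccc(C)cc3)c(Br)c2OS(=O)(=O)c3ccc(C)cc3)CCC1=O | intermediate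
11 | rac-4-{[3-bromo-2,4,6-tris(tosyloxy)phenyl]methyl}-2-methoxycyclohex-2-en-1-one | COC1=CC(Cc2c(OS(=O)(=O)c3ccc(C)cc3)cc(OS(=O)(=O)c3ccc(C)cc3)c(Br)c2OS(=O)(=O)c3ccc(C)cc3)CCC1=O | intermediate
12 | 4-{[3-bromo-2,4,6-tris(tosyloxy)phenyl]methyl}-2-methoxyphenol | COc1cc(Cc2c(OS(=O)(=O)c3ccc(C)cc3)cc(OS(=O)(=O)c3ccc(C)cc3)c(Br)c2OS(=O)(=O)c3ccc(C)cc3)ccc1O | intermediate
13 | 2,3-dibromo-4-{[3-bromo-2,4,6-tris(tosyloxy)phenyl]methyl}-6-methoxyphenol | COc1cc(Cc2c(OS(=O)(=O)c3ccc(C)cc3)cc(OS(=O)(=O)c3ccc(C)cc3)c(Br)c2OS(=O)(=O)c3ccc(C)cc3)c(Br)c(Br)c1O | intermediate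
14 | 2-bromo-4-[(2,3-dibromo-4-hydroxy-5-methoxyphenyl)methyl]benzene-1,3,5-triol | COc1cc(Cc2c(O)cc(O)c(Br)c2O)c(Br)c(Br)c1O | intermediate
15 | vidalol A, 2-bromo-4-[(2,3-dibromo-4,5-dihydroxyphenyl)methyl]benzene-1,3,5-triol (no stereocentre) | Oc1cc(Cc2c(O)cc(O)c(Br)c2O)c(Br)c(Br)c1O | target

Total step count: 9. Longest linear sequence: 9 steps, from 1 to 15.

Steps most likely to fail

Step 5.
- What may go wrong: self-condensation of the aldehyde, oligomerisation of the vinyl ketone, gradual loss of the amine by sulfonyl transfer from ring B, or an aldol that stalls before dehydration.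
- The fallback sets out from 7 and comes back at 11. It makes the same C1–C2 and C5–C6 bonds without any amine.
- Aldehyde 7 is converted with Me3SiCl, NaI and Et3N in MeCN into its silyl enol ether, (Z)-{3-[3-bromo-2,4,6-tris(tosyloxy)phenyl]prop-1-en-1-yl}oxy(trimethyl)silane F1.
- A Mukaiyama–Michael addition of this compound to 8 (BF3·OEt2, iPrOH, CH2Cl2–MeNO2, −78 °C) should give keto aldehyde 9, which is isolated this time.
- An acid-catalysed aldol condensation (TsOH·H2O cat., toluene, 80 °C, removal of water) then closes 9 to 11.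

Step 6.
- What may go wrong: hydrolytic loss of the enol-ether methyl group in warm acidic DMSO before dehydrogenation, or insertion of zerovalent palladium into the C3′–Br bond with loss of that bromine.
- The fallback sets out from 11 and comes back at 12. It runs acid-free at or below room temperature.
- Kinetic deprotonation at C3 with LiN(SiMe3)2 in THF at −78 °C and trapping with Me3SiCl gives the cross-conjugated silyl dienol ether, rac-[(4-{[3-bromo-2,4,6-tris(tosyloxy)phenyl]methyl}-6-methoxycyclohexa-1,5-dien-1-yl)oxy]trimethylsilane F2.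
- Saegusa–Ito oxidation with Pd(OAc)2 (1 equiv) in MeCN at rt should give the dienone, which tautomerises to 12.

Step 1.
- What may go wrong: overrun to double bromination, or ipso attack with loss of the formyl group.
- The fallback sets out from 1 and comes back at 4. It brominates a ring that carries only one free hydroxyl.
- Two equivalents of 3 with Et3N in CH2Cl2–MeCN at −10 °C should leave one chelated ortho hydroxyl free and give 2-hydroxy-4,6-bis(tosyloxy)benzaldehyde F3.
- One equivalent of NBS in MeCN then places a single bromine ortho to that hydroxyl, giving 3-bromo-2-hydroxy-4,6-bis(tosyloxy)benzaldehyde F4. Bromination para to the hydroxyl would give 3-bromo-6-hydroxy-2,4-bis(tosyloxy)benzaldehyde F5. A second bromination is disfavoured on this much poorer ring.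
- Sulfonylation of the remaining hydroxyl (3, Et3N, 4-(dimethylamino)pyridine, CH2Cl2) turns either isomer into the same compound 4.

Further compounds
F1 | step 5 | (Z)-{3-[3-bromo-2,4,6-tris(tosyloxy)phenyl]prop-1-en-1-yl}oxy(trimethyl)silane | C[Si](C)(C)O/C=C\Cc1c(OS(=O)(=O)c2ccc(C)cc2)cc(OS(=O)(=O)c2ccc(C)cc2)c(Br)c1OS(=O)(=O)c2ccc(C)cc2
F2 | step 6 | rac-[(4-{[3-bromo-2,4,6-tris(tosyloxy)phenyl]methyl}-6-methoxycyclohexa-1,5-dien-1-yl)oxy]trimethylsilane | COC1=CC(Cc2c(OS(=O)(=O)c3ccc(C)cc3)cc(OS(=O)(=O)c3ccc(C)cc3)c(Br)c2OS(=O)(=O)c3ccc(C)cc3)CC=C1O[Si](C)(C)C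
F3 | step 1 | 2-hydroxy-4,6-bis(tosyloxy)benzaldehyde | O=Cc1c(O)cc(OS(=O)(=O)c2ccc(C)cc2)cc1OS(=O)(=O)c2ccc(C)cc2
F4 | step 1 | 3-bromo-2-hydroxy-4,6-bis(tosyloxy)benzaldehyde | O=Cc1c(O)c(Br)c(OS(=O)(=O)c2ccc(C)cc2)cc1OS(=O)(=O)c2ccc(C)cc2
F5 | step 1 | 3-bromo-6-hydroxy-2,4-bis(tosyloxy)benzaldehyde | O=Cc1c(O)cc(OS(=O)(=O)c2ccc(C)cc2)c(Br)c1OS(=O)(=O)c2ccc(C)cc2
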